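The numbers of this flask are invented; the result is computed.

It was impossible, I told the board, for this flask to use up its electrophile faster than the gas could pay for it.

electrophile 0.31 M; gas 67 mM (held); time 3.0 h

1. part of the electrophile that has reacted at 3.0 h
2. share of free nucleophile in free nucleophile and protonated nucleophile together, at 3.0 h

- at the start none of nucleophile is dissolved
- run time (flask): 3.0 h

    nucleophile + acid set free ⇌ protonated nucleophile, settled at all times (K1 = 18000 M⁻¹)
    nucleophile ⇌ dormant form (K2 = 62, k2 = 0.0032 min⁻¹)
    gas ⇌ nucleophile, rate k3*(csat - [nucleophile]) (k3 = 0.061 min⁻¹, csat = 67 mM)
    acid set free → by-product carried off (k4 = 0.0042 min⁻¹)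
    electrophile + nucleophile → acid set free + product (k5 = 1.6 M⁻¹ min⁻¹)

Dissolving stopped at the saturation concentration, so the gas delivered at best 4.09 mM min⁻¹. Each electrophile converted cost two nucleophiles, one reacting and one bound by the acid set free, because early free nucleophile near 3.88 mM made K1 times c(nucleophile) 69.9. I therefore took as my measure the feed time, twice the electrophile charged divided by that delivery: 2.53 h.

I set up two extreme versions. With instant reaction, the flask finished at the feed time, earlier than 3.0 h, and gas transfer was the rate-limiting step. With instant gas, c(nucleophile) stood at saturation and the electrophile decayed with time constant 9.33 min, halving every 6.47 min.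

The real flask lay behind both. With the electrophile as charged, free nucleophile had a half-life of 1.4 min against the reaction with it, short against the run, so early on it stayed balanced between delivery and consumption. I carried that balance through the later run as an assumption, which made the two times add: reaching conversion X took the feed time times X, plus the time constant times ln(1/(1−X)). Charging the whole feed time and giving the remainder to the tail left 4.81%, so I committed to 95.2% reacted. On the same assumption, free nucleophile stood near 37.6 mM at the end; against a bound form of about 0.31 M, my estimate of its share was 10.8%.

The forecast gave 95.5% and 6%, on the ground that “Gas transfer is the bottleneck”. On the share, my figure stood higher than the forecast's.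

The simulation gave 94.8% and 9.37%.

In this flask, the added times at 94.8% came to 2.86 h of the 3.0 h. The answer to c moved by 5 points at 0.348 M of electrophile or at 2.73 h, and a shift of that size would have put the forecast in doubt. The neighbour charged with 0.53 M had a feed time of 4.32 h, longer than its run, so the feed paid for 69.4%. That neighbour gave 65.3%, where the added times came to 2.99 h, and it ended with 35% of its electrophile still there.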